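**Plan**

1. Retrosynthesis: the pyran CH= carbon (C1) of the quinone methide half is cut last (orthoformate closure of a resorcinol–alcohol). The western carbocycle is then cut at C4a–C5 and C6–C7 into a 4-silyloxy-2-pyrone (pyrone C3–C6 = C7, C8, C8a, C4a; its O1–C2(=O) bridge leaves as CO2) and 1-(triisopropylsilyloxy)propyne (C5–Me, C6–O). The linker C–C bond to pyrone C3 is cut to an o-quinone methide of the eastern lactone.
2. Enabling feature: the western ring carries oxygen at C6 and C8 (meta), carbon substituents at C7 and C4a, and a free C8a. This is the pattern that a 3,6-disubstituted 4-oxy-2-pyrone and an ynol ether give after CO2 extrusion. The eastern benzene ring has the same pattern and is made the same way from the same pyrone.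
3. Forward order: hydroxybutanoate → pyrone 6; 6 + siloxypropyne → eastern benzene ring → isochromanone 17; 17 + acetaldehyde + 6 → linked pyrone 21; second benzannulation builds the western benzene ring; orthoformate closes the pyran ring and gives the quinone methide.
4. Stereochemistry: all four ring stereocentres come from ethyl (R)-3-hydroxybutanoate (C3) and its anti-selective Fráter–Seebach methylation (C4). The linker centre comes from a catalyst-controlled addition to the o-quinone methide. The benzannulations create no stereocentre.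

Key step: step 13

Assumption: one pseudo-enantiomer of the cinchona squaramide of step 11 is taken to deliver the linker configuration drawn; a calibration run settles the choice.

**Route**

Step 1
Reactants: 1 ethyl (3R)-3-hydroxybutanoate
Product: 2 ethyl (2R,3R)-3-hydroxy-2-methylbutanoate
Conditions: LiN(i-Pr)2 (2.2 equiv), THF, −78 → −20 °C; MeI, DMPU, −78 → 0 °C
Reagents that add atoms: methyl iodide, CI
Why: Fráter–Seebach alkylation, in which the chelated lithium alkoxide–enolate should be methylated anti to the C3 methyl group, setting the (2R) centre with the anti relationship of the citrinin side chain.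

Step 2
Reactants: 2 ethyl (2R,3R)-3-hydroxy-2-methylbutanoate
Product: 3 ethyl (2R,3R)-3-[(tert-butyldimethylsilyl)oxy]-2-methylbutanoate
Conditions: TBSCl, imidazole, DMF, rt
Reagents that add atoms: tert-butyldimethylsilyl chloride, CC(C)(C)[Si](C)(C)Cl
Why: Standard silylation of a secondary alcohol masks the hydroxyl for the enolate chemistry that follows and touches no stereocentre.

Step 3
Reactants: 3 ethyl (2R,3R)-3-[(tert-butyldimethylsilyl)oxy]-2-methylbutanoate; 4 methyl acetoacetate
Product: 5 methyl (6R,7R)-7-[(tert-butyldimethylsilyl)oxy]-6-methyl-3,5-dioxooctanoate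
Conditions: 4 (2.5 equiv), NaH then n-BuLi, THF, 0 °C; add 3, 0 °C → rt; aq HCl
Reagents that add atoms: none
Why: Claisen acylation of the acetoacetate dianion, whose γ-carbanion should attack the ester carbonyl; the product is stored as its enolate, which protects the α-stereocentre and the β-silyloxy group from epimerization and elimination.

Step 4
Reactants: 5 methyl (6R,7R)-7-[(tert-butyldimethylsilyl)oxy]-6-methyl-3,5-dioxooctanoate
Product: 6 6-[(2R,3R)-3-[(tert-butyldimethylsilyl)oxy]butan-2-yl]-4-hydroxy-2H-pyran-2-one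
Conditions: DBU, toluene, 60 °C; then 1 M HCl
Reagents that add atoms: none
Why: Base-mediated lactonization of a 3,5-dioxo ester (enol oxygen onto the methyl ester) is the standard route to 4-hydroxy-6-alkyl-2-pyrones, and the product is held as its pyronate so that the side-chain centre is not enolized.

Step 5
Reactants: 7 1-propynyllithium
Product: 9 triisopropyl(prop-1-yn-1-yloxy)silane, via lithium prop-1-yn-1-olate 8 (not isolated)
Conditions: t-BuOOH, LiN(SiMe3)2, THF, −78 °C; 7, −78 → 0 °C; TIPSOTf, −78 → 0 °C
Reagents that add atoms: tert-butyl hydroperoxide, CC(C)(C)OO; triisopropylsilyl triflate, CC(C)[Si](C(C)C)(C(C)C)OS(=O)(=O)C(F)(F)F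
Why: Oxidation of a lithium acetylide by lithium tert-butyl peroxide to the ynolate, followed by O-silylation with the bulky silyl triflate, should give the isolable siloxyalkyne.

Step 6
Reactants: 6 6-[(2R,3R)-3-[(tert-butyldimethylsilyl)oxy]butan-2-yl]-4-hydroxy-2H-pyran-2-one
Product: 10 4-[(tert-butyldimethylsilyl)oxy]-6-[(2R,3R)-3-[(tert-butyldimethylsilyl)oxy]butan-2-yl]-2H-pyran-2-one
Conditions: TBSCl, imidazole, CH2Cl2, rt; non-aqueous work-up
Reagents that add atoms: tert-butyldimethylsilyl chloride, CC(C)(C)[Si](C)(C)Cl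
Why: O-silylation of the acidic 4-hydroxyl removes the proton that would otherwise add to the siloxyalkyne and turns C3 into the carbon of a silyl dienol ether.

Step 7
Reactants: 10 4-[(tert-butyldimethylsilyl)oxy]-6-[(2R,3R)-3-[(tert-butyldimethylsilyl)oxy]butan-2-yl]-2H-pyran-2-one; 9 triisopropyl(prop-1-yn-1-yloxy)silane
Product: 12 1-[(2S,3R)-3-[(tert-butyldimethylsilyl)oxy]butan-2-yl]-5-[(tert-butyldimethylsilyl)oxy]-2-methyl-3-[(triisopropylsilyl)oxy]benzene, via bicyclic lactone adduct 11 (not isolated)
Conditions: 9 (1.5 equiv), Tf2NH (5 mol %), ClCH2CH2Cl, −20 °C → rt, then 60 °C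
Reagents that add atoms: none
Why: Acid-catalysed inverse-demand formal [4+2] cycloaddition of a 2-pyrone with a siloxyalkyne followed by retro-[4+2] loss of CO2 (pyrone–alkyne benzannulation); polarity matching (methyl-bearing alkyne carbon to the electrophilic pyrone C6, oxygen-bearing carbon to the nucleophilic C3) should place the methyl group next to the side chain, and no stereocentre is formed.

Step 8
Reactants: 12 1-[(2S,3R)-3-[(tert-butyldimethylsilyl)oxy]butan-2-yl]-5-[(tert-butyldimethylsilyl)oxy]-2-methyl-3-[(triisopropylsilyl)oxy]benzene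
Product: 13 5-[(2S,3R)-3-hydroxybutan-2-yl]-4-methylbenzene-1,3-diol
Conditions: Bu4NF, AcOH, THF, 0 °C → rt
Reagents that add atoms: none
Why: Fluoride cleavage of the aryl and alkyl silyl ethers, buffered with acetic acid so that the air-sensitive resorcinol stays protonated.

Step 9
Reactants: 13 5-[(2S,3R)-3-hydroxybutan-2-yl]-4-methylbenzene-1,3-diol
Product: 17 (3R,4S)-6,8-dihydroxy-3,4,5-trimethyl-3,4-dihydro-1H-isochromen-1-one, via decarboxycitrinin quinone methide 14 (not isolated), via ring-opened hydroxy aldehyde 15 (not isolated), via hydroxy acid 16 (not isolated)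
Conditions: HC(OEt)3, TFA, CH2Cl2, 0 °C → rt; evaporate; Ag2O, aq NaOH, 50 °C; then 2 M HCl
Reagents that add atoms: triethyl orthoformate, CCOC(OCC)OCC; water, O
Why: Orthoformate formylation delivered through the side-chain oxygen (oxa-Pictet–Spengler-type closure at the carbon para to one hydroxyl, as in citrinin syntheses) should give the quinone methide, whose hydrate is the lactol of a salicylaldehyde that Ag2O in alkali should oxidise to the acid (Tollens-type oxidation of phenolic aldehydes), and acidification should lactonise with retention at C3.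

Step 10
Reactants: 17 (3R,4S)-6,8-dihydroxy-3,4,5-trimethyl-3,4-dihydro-1H-isochromen-1-one; 18 acetaldehyde
Product: 19 (3R,4S)-6,8-dihydroxy-3,4,5-trimethyl-7-[1-(4-methylbenzenesulfonyl)ethyl]-3,4-dihydro-1H-isochromen-1-one (mixture of epimers at the sulfonyl carbon)
Conditions: 18 (3 equiv), TolSO2Na, HCO2H/H2O, rt
Reagents that add atoms: sodium p-toluenesulfinate, [Na+].[O-]S(=O)c1ccc(C)cc1
Why: Acid-mediated three-component α-sulfonylalkylation (hydroxyalkylation of the only free ring carbon, which lies between the two hydroxyls, then capture of the benzylic cation by sulfinate) is the usual entry to 2-(1-sulfonylalkyl)phenols; the new centre is destroyed in step 11 and so need not be controlled.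

Step 11
Reactants: 19 (3R,4S)-6,8-dihydroxy-3,4,5-trimethyl-7-[1-(4-methylbenzenesulfonyl)ethyl]-3,4-dihydro-1H-isochromen-1-one; 6 6-[(2R,3R)-3-[(tert-butyldimethylsilyl)oxy]butan-2-yl]-4-hydroxy-2H-pyran-2-one
Product: 21 6-[(2R,3R)-3-[(tert-butyldimethylsilyl)oxy]butan-2-yl]-3-{(1R)-1-[(3R,4S)-6,8-dihydroxy-3,4,5-trimethyl-1-oxo-3,4-dihydro-1H-isochromen-7-yl]ethyl}-4-hydroxy-2H-pyran-2-one, via o-quinone methide 20 (not isolated)
Conditions: 6 (1.2 equiv), quinine- or quinidine-derived squaramide (10 mol %, pseudo-enantiomer giving the (R) linker centre of 21), Na2CO3 (solid), CH2Cl2, 0 °C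
Reagents that add atoms: none
Why: Base-induced 1,4-elimination of sulfinate releases the o-quinone methide in low concentration, and the bifunctional squaramide (ion-paired to the pyronate, hydrogen-bonded to the quinone methide carbonyl) should direct pyrone C3 to one face (organocatalytic asymmetric conjugate addition of 1,3-dicarbonyl-type nucleophiles to o-quinone methides formed in the flask), so the linker centre is set by the catalyst and not by the remote ring centres.

Step 12
Reactants: 21 6-[(2R,3R)-3-[(tert-butyldimethylsilyl)oxy]butan-2-yl]-3-{(1R)-1-[(3R,4S)-6,8-dihydroxy-3,4,5-trimethyl-1-oxo-3,4-dihydro-1H-isochromen-7-yl]ethyl}-4-hydroxy-2H-pyran-2-one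
Product: 22 tris(tert-butyldimethylsilyl) ether of 21 (silyl groups on the pyrone 4-oxygen and on the 6- and 8-oxygens of the isochromenone)
Conditions: TBSOTf, 2,6-lutidine, CH2Cl2, 0 °C → rt
Reagents that add atoms: tert-butyldimethylsilyl triflate, CC(C)(C)[Si](C)(C)OS(=O)(=O)C(F)(F)F
Why: Exhaustive silylation with the silyl triflate caps the pyrone hydroxyl and both hindered phenols, so that no O–H can protonate the siloxyalkyne and the o-quinone methide cannot re-form (no retro-Michael loss of the linker centre).

Step 13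
Reactants: 22 tris(tert-butyldimethylsilyl) ether of 21; 9 triisopropyl(prop-1-yn-1-yloxy)silane
Product: 24 (3R,4S)-6,8-bis[(tert-butyldimethylsilyl)oxy]-7-{(1S)-1-[6-[(tert-butyldimethylsilyl)oxy]-4-[(2S,3R)-3-[(tert-butyldimethylsilyl)oxy]butan-2-yl]-3-methyl-2-[(triisopropylsilyl)oxy]phenyl]ethyl}-3,4,5-trimethyl-3,4-dihydro-1H-isochromen-1-one, via bicyclic lactone adduct 23 (not isolated)
Conditions: 9 (2 equiv), Tf2NH (10 mol %), ClCH2CH2Cl, −20 °C → rt, then 60 °C
Reagents that add atoms: none
Why: Tf2NH is silylated in the flask to a silyl triflimide that silylates the pyrone carbonyl oxygen; the resulting 2,4-bis(silyloxy)pyrylium ion is attacked at C6 by the methyl-bearing carbon of the siloxyalkyne, the silyl ketenium carbon so formed is captured by C3 of the cyclic silyl ketene acetal, and loss of the silyl cation gives the 2-oxabicyclo[2.2.2]octa-5,7-dien-3-one 23, which aromatises by retro-[4+2] extrusion of CO2. The closest known reaction type is the inverse-electron-demand Diels–Alder/retro-Diels–Alder benzannulation of 2-pyrones with ynamines, ynol ethers or siloxyalkynes, run thermally or with acid catalysis. The one ring that is closed, the western carbocycle, is closed by an intermolecular formal [4+2] addition across C3 and C6 of the pyrone (first bond by conjugate addition to the pyrylium, second by six-membered closure of the dienol ether onto the ketenium), and it becomes a benzene ring when the O–C(=O) bridge leaves. No stereocentre is created: the two bridgehead centres of 23 vanish with CO2, and the linker and side-chain centres have no pathway to epimerize under these aprotic conditions. The step needs regioselectivity (oxygen-bearing alkyne carbon to C3, methyl-bearing carbon to C6), which the matched polarity of both partners secures, and chemoselectivity for the pyrone, which is secured by silylation of every hydroxyl and by the fully substituted eastern arene offering no position to the ketenium.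

Step 14
Reactants: 24 penta-silylated biaryl-ethane from step 13
Product: 25 (3R,4S)-7-{(1S)-1-[2,6-dihydroxy-4-[(2S,3R)-3-hydroxybutan-2-yl]-3-methylphenyl]ethyl}-6,8-dihydroxy-3,4,5-trimethyl-3,4-dihydro-1H-isochromen-1-one
Conditions: Bu4NF, AcOH, THF, 0 °C → rt
Reagents that add atoms: none
Why: Global fluoride desilylation of four TBS ethers and the TIPS ether, with acetic acid buffering to protect the lactone and the electron-rich bis-resorcinol from base and air (the change of the linker descriptor from R to S between 21 and 24/25 is only a change of priorities).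

Step 15
Reactants: 25 pentahydroxy biaryl-ethane from step 14
Product: 26 dicitrinone H
Conditions: HC(OEt)3, TFA, CH2Cl2, 0 °C → rt; then dilute aq HCl
Reagents that add atoms: triethyl orthoformate, CCOC(OCC)OCC
Why: Orthoformate formylation at the only unsubstituted aromatic carbon (C8a of the western ring), closure of the secondary hydroxyl onto the aryl-stabilised oxocarbenium ion (oxa-Pictet–Spengler type, the classical last step of citrinin syntheses) and loss of ethanol should give the quinone methide with both pyran stereocentres untouched.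

**Compound list**

1 | ethyl (3R)-3-hydroxybutanoate | O[C@H](C)CC(=O)OCC | starting material
2 | ethyl (2R,3R)-3-hydroxy-2-methylbutanoate | O[C@H](C)[C@H](C(=O)OCC)C | intermediate
3 | ethyl (2R,3R)-3-[(tert-butyldimethylsilyl)oxy]-2-methylbutanoate | CC(C)(C)[Si](C)(C)O[C@H](C)[C@H](C(=O)OCC)C | intermediate
4 | methyl acetoacetate | COC(=O)CC(C)=O | starting material
5 | methyl (6R,7R)-7-[(tert-butyldimethylsilyl)oxy]-6-methyl-3,5-dioxooctanoate | CC(C)(C)[Si](C)(C)O[C@H](C)[C@H](C(=O)CC(=O)CC(=O)OC)C | intermediate
6 | 6-[(2R,3R)-3-[(tert-butyldimethylsilyl)oxy]butan-2-yl]-4-hydroxy-2H-pyran-2-one | CC(C)(C)[Si](C)(C)O[C@H](C)[C@H](C1=CC(O)=CC(=O)O1)C | intermediate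
7 | 1-propynyllithium | [Li]C#CC | starting material
8 | lithium prop-1-yn-1-olate | CC#C[O-].[Li+] | intermediate
9 | triisopropyl(prop-1-yn-1-yloxy)silane | CC#CO[Si](C(C)C)(C(C)C)C(C)C | intermediate
10 | 4-[(tert-butyldimethylsilyl)oxy]-6-[(2R,3R)-3-[(tert-butyldimethylsilyl)oxy]butan-2-yl]-2H-pyran-2-one | CC(C)(C)[Si](C)(C)O[C@H](C)[C@H](C1=CC(O[Si](C)(C)C(C)(C)C)=CC(=O)O1)C | intermediate
11 | 5-[(tert-butyldimethylsilyl)oxy]-1-[(2R,3R)-3-[(tert-butyldimethylsilyl)oxy]butan-2-yl]-7-methyl-8-[(triisopropylsilyl)oxy]-2-oxabicyclo[2.2.2]octa-5,7-dien-3-one (either bridgehead configuration) | CC(C)(C)[Si](C)(C)O[C@H](C)[C@H](C12OC(=O)C(C(O[Si](C(C)C)(C(C)C)C(C)C)=C1C)C(O[Si](C)(C)C(C)(C)C)=C2)C | intermediate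
12 | 1-[(2S,3R)-3-[(tert-butyldimethylsilyl)oxy]butan-2-yl]-5-[(tert-butyldimethylsilyl)oxy]-2-methyl-3-[(triisopropylsilyl)oxy]benzene | CC(C)(C)[Si](C)(C)O[C@H](C)[C@H](c1cc(O[Si](C)(C)C(C)(C)C)cc(O[Si](C(C)C)(C(C)C)C(C)C)c1C)C | intermediate
13 | 5-[(2S,3R)-3-hydroxybutan-2-yl]-4-methylbenzene-1,3-diol | O[C@H](C)[C@H](c1cc(O)cc(O)c1C)C | intermediate
14 | decarboxycitrinin, (3R,4S)-6-hydroxy-3,4,5-trimethyl-3,4-dihydro-8H-isochromen-8-one | CC1=C2C(=CO[C@H](C)[C@H]2C)C(=O)C=C1O | intermediate
15 | 2,4-dihydroxy-6-[(2S,3R)-3-hydroxybutan-2-yl]-5-methylbenzaldehyde | O=Cc1c(O)cc(O)c(C)c1[C@H](C)[C@@H](C)O | intermediate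
16 | 2,4-dihydroxy-6-[(2S,3R)-3-hydroxybutan-2-yl]-5-methylbenzoic acid | OC(=O)c1c(O)cc(O)c(C)c1[C@H](C)[C@@H](C)O | intermediate
17 | (3R,4S)-6,8-dihydroxy-3,4,5-trimethyl-3,4-dihydro-1H-isochromen-1-one | Oc1cc(O)c(C)c2c1C(=O)O[C@H](C)[C@H]2C | intermediate
18 | acetaldehyde | CC=O | starting material
19 | (3R,4S)-6,8-dihydroxy-3,4,5-trimethyl-7-[1-(4-methylbenzenesulfonyl)ethyl]-3,4-dihydro-1H-isochromen-1-one | CC(c1c(O)c(C)c2c(c1O)C(=O)O[C@H](C)[C@H]2C)S(=O)(=O)c1ccc(C)cc1 | intermediate
20 | (3R,4S)-7-ethylidene-8-hydroxy-3,4,5-trimethyl-3,4-dihydro-1H-isochromene-1,6(7H)-dione | CC=C1C(=O)C(C)=C2C(=C1O)C(=O)O[C@H](C)[C@H]2C | intermediate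
21 | 6-[(2R,3R)-3-[(tert-butyldimethylsilyl)oxy]butan-2-yl]-3-{(1R)-1-[(3R,4S)-6,8-dihydroxy-3,4,5-trimethyl-1-oxo-3,4-dihydro-1H-isochromen-7-yl]ethyl}-4-hydroxy-2H-pyran-2-one | CC(C)(C)[Si](C)(C)O[C@H](C)[C@H](C1=CC(O)=C([C@H](C)c2c(O)c(C)c3c(c2O)C(=O)O[C@H](C)[C@H]3C)C(=O)O1)C | intermediate
22 | tris(tert-butyldimethylsilyl) ether of 21 (pyrone 4-O, isochromenone 6-O and 8-O) | CC(C)(C)[Si](C)(C)O[C@H](C)[C@H](C1=CC(O[Si](C)(C)C(C)(C)C)=C([C@H](C)c2c(O[Si](C)(C)C(C)(C)C)c(C)c3c(c2O[Si](C)(C)C(C)(C)C)C(=O)O[C@H](C)[C@H]3C)C(=O)O1)C | intermediate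
23 | 2-oxabicyclo[2.2.2]octa-5,7-dien-3-one adduct of 22 and 9 (C1 side chain, C4 linker, C5 OTBS, C7 methyl, C8 OTIPS; either bridgehead configuration) | CC(C)(C)[Si](C)(C)O[C@H](C)[C@H](C12OC(=O)C([C@H](C)c3c(O[Si](C)(C)C(C)(C)C)c(C)c4c(c3O[Si](C)(C)C(C)(C)C)C(=O)O[C@H](C)[C@H]4C)(C(O[Si](C(C)C)(C(C)C)C(C)C)=C1C)C(O[Si](C)(C)C(C)(C)C)=C2)C | intermediate
24 | (3R,4S)-6,8-bis[(tert-butyldimethylsilyl)oxy]-7-{(1S)-1-[6-[(tert-butyldimethylsilyl)oxy]-4-[(2S,3R)-3-[(tert-butyldimethylsilyl)oxy]butan-2-yl]-3-methyl-2-[(triisopropylsilyl)oxy]phenyl]ethyl}-3,4,5-trimethyl-3,4-dihydro-1H-isochromen-1-one | Cc1c(O[Si](C(C)C)(C(C)C)C(C)C)c([C@H](C)c2c(O[Si](C)(C)C(C)(C)C)c(C)c3c(c2O[Si](C)(C)C(C)(C)C)C(=O)O[C@H](C)[C@H]3C)c(O[Si](C)(C)C(C)(C)C)cc1[C@H](C)[C@@H](C)O[Si](C)(C)C(C)(C)C | intermediate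
25 | (3R,4S)-7-{(1S)-1-[2,6-dihydroxy-4-[(2S,3R)-3-hydroxybutan-2-yl]-3-methylphenyl]ethyl}-6,8-dihydroxy-3,4,5-trimethyl-3,4-dihydro-1H-isochromen-1-one | Cc1c(O)c([C@H](C)c2c(O)c(C)c3c(c2O)C(=O)O[C@H](C)[C@H]3C)c(O)cc1[C@H](C)[C@@H](C)O | intermediate
26 | dicitrinone H | CC1=C2C(=CO[C@H](C)[C@H]2C)C(=O)C([C@H](C)c2c(O)c(C)c3c(c2O)C(=O)O[C@H](C)[C@H]3C)=C1O | target

**Totals**

Total step count: 15. Longest linear sequence: 14 steps (steps 1–4 and 6–15, from compound 1); step 5 is a one-step side branch.

**Steps most likely to fail, with fallbacks**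

Step 13. The cycloaddition may stall because bond formation at pyrone C3 has to create a quaternary bridgehead next to the bulky 1-arylethyl group, or the acid-activated siloxyalkyne may be consumed by self-condensation before it engages the hindered pyrone. The fallback moves the benzannulation off the hindered substrate: it sets out from 19 and uses the resorcinol 13, whose benzene ring was already made by the same reaction on the unhindered pyrone 10 in step 7. Under the conditions of step 11 (squaramide, using the pseudo-enantiomer that gives 25; solid Na2CO3) the o-quinone methide 20 is formed from 19 and is attacked by 13 through its carbon between the two hydroxyls, a catalyst-controlled Friedel–Crafts alkylation of a phenol by an o-quinone methide. This gives 25 directly, where the fallback comes back to the route; it makes no compound outside the list (F0). The selectivity to be watched there is attack at the carbon between the hydroxyls of 13 and not at the carbon next to its side chain.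

Step 11. Facial selectivity may be poor on a methyl-substituted, doubly ortho-oxygenated quinone methide; the quinone methide may tautomerize to the vinylphenol; or the adduct may lose configuration by retro-Michael reaction. The fallback sets the linker centre by asymmetric reduction and sets out from 17. Pechmann condensation of 17 with ethyl acetoacetate (MeSO3H) should give the tricyclic 4-methylcoumarin F1 (new C–C bond at C7, lactone through the C6 oxygen). Copper hydride conjugate reduction (Cu(OAc)2, (R)- or (S)-DTBM-SEGPHOS, (EtO)2MeSiH, t-BuOH) then sets the methyl-bearing centre in the 4-methyl-3,4-dihydrocoumarin F2. C-Acetylation of its lactone enolate (LiN(SiMe3)2, 1-acetylimidazole) gives the 3-acetyl-dihydrocoumarin F3, an aryl ester of a substituted acetoacetic acid. Its polyanion (NaH, n-BuLi) is acylated with ester 3 as in step 3, and on treatment with DBU the enol oxygen attacks the aryl lactone carbonyl, forming the pyrone ring and releasing the phenol. This gives 21, where the fallback comes back to the route.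

Step 9. Formylation may partly go to the carbon between the two hydroxyls of 13 instead of through the tethered oxygen, and the electron-rich resorcinol may be over-oxidised or deformylated in the alkaline silver oxidation. The fallback introduces the lactone carbon at the carboxyl level on the protected arene and sets out from 12. Bromination with NBS (MeCN, 0 °C) para to the triisopropylsilyloxy group gives the aryl bromide F4. Palladium-catalysed methoxycarbonylation (Pd(OAc)2, di(1-adamantyl)-n-butylphosphine, CO, MeOH, Et3N) gives the methyl benzoate F5. Bu4NF followed by dilute acid removes the three silyl groups and closes the lactone with loss of methanol. This gives 17, where the fallback comes back to the route.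

**Further compounds**

F0 | step 13 | none | none
F1 | step 11 | tricyclic 4-methylcoumarin of 17 (coumarin C4 on C7, lactone oxygen on C6 of 17, 8-OH free) | CC1=CC(=O)Oc2c(C)c3c(c(O)c12)C(=O)O[C@H](C)[C@H]3C
F2 | step 11 | (S)-4-methyl-3,4-dihydrocoumarin obtained from F1 | O=C1C[C@H](C)c2c(O1)c(C)c3c(c2O)C(=O)O[C@H](C)[C@H]3C
F3 | step 11 | 3-acetyl derivative of F2 (either configuration at C3 of the dihydrocoumarin) | O=C1C(C(C)=O)[C@H](C)c2c(O1)c(C)c3c(c2O)C(=O)O[C@H](C)[C@H]3C
F4 | step 9 | 2-bromo-3-[(tert-butyldimethylsilyl)oxy]-1-[(2S,3R)-3-[(tert-butyldimethylsilyl)oxy]butan-2-yl]-6-methyl-5-[(triisopropylsilyl)oxy]benzene | CC(C)(C)[Si](C)(C)O[C@H](C)[C@H](c1c(Br)c(O[Si](C)(C)C(C)(C)C)cc(O[Si](C(C)C)(C(C)C)C(C)C)c1C)C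
F5 | step 9 | methyl 2-[(tert-butyldimethylsilyl)oxy]-6-[(2S,3R)-3-[(tert-butyldimethylsilyl)oxy]butan-2-yl]-5-methyl-4-[(triisopropylsilyl)oxy]benzoate | CC(C)(C)[Si](C)(C)O[C@H](C)[C@H](c1c(C(=O)OC)c(O[Si](C)(C)C(C)(C)C)cc(O[Si](C(C)C)(C(C)C)C(C)C)c1C)C
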